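All runs come from a simulation for substances that don't exist, and the scatter is random.

Temperature is what separates the flasks asked about: alpha, gamma and zeta each stay at one temperature for 20 min, while beta goes from −20 °C to 20 °C at 6.0 min.

| setting | elm | larch | ash | alpha | zeta | beta | gamma |
|---|---|---|---|---|---|---|---|
| substrate | 0.075 M | 0.11 M | 0.15 M | 0.15 M | 0.15 M | 0.15 M | 0.15 M |
| free catalyst | 0.30 mM | 0.30 mM | 0.15 mM | 0.30 mM | 0.30 mM | 0.30 mM | 0.30 mM |
| temperature | −25 °C | 0 °C | −25 °C | −20 °C | 20 °C |  | 0 °C |
| remark | run made earlier | run made earlier | run made earlier |  |  | at −20 °C until 6.0 min, from then on at 20 °C |  |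
| time |  |  |  | 20 min | 20 min | 20 min | 20 min |

| run | time / min | target / % | substrate / % |
|---|---|---|---|
| elm | 2.00 | 1.0 | 99.0 |
| elm | 4.00 | 1.5 | 98.2 |
| elm | 6.00 | 2.1 | 97.9 |
| elm | 12.0 | 4.0 | 95.9 |
| elm | 25.0 | 9.1 | 90.5 |
| larch | 0.667 | 1.9 | 98.1 |
| larch | 2.00 | 5.0 | 94.4 |
| larch | 4.00 | 10.4 | 89.8 |
| larch | 6.00 | 14.8 | 84.9 |
| larch | 10.0 | 22.8 | 77.3 |
| ash | 2.00 | 0.5 | 99.8 |
| ash | 4.00 | 0.6 | 99.0 |
| ash | 6.00 | 0.7 | 99.1 |
| ash | 12.0 | 1.4 | 98.4 |
| ash | 25.0 | 3.0 | 96.8 |

(readings scatter by 0.3 percentage points)

- which flask leads in amount of target, in percent of the substrate charged ("all alike" within 1.5 percentage points) (alpha / zeta / beta / gamma / all alike)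
- how much target is there at the end, in percent of the substrate charged: alpha
- how much target is there at the end, in percent of the substrate charged: zeta
- how much target is there at the end, in percent of the substrate charged: beta
- how much target is there at the end, in percent of the substrate charged: gamma



So the substrate curve of a flask is replaced by its mean, one first-order constant. Larch at 0 °C still holds 77.3% of its substrate after 10.0 min, which makes a mean first-order constant of 0.0257 min⁻¹. But a mean can hide a slope, so larch is split: the stretch up to 4.00 min reads 0.0269 min⁻¹, the rest reads less, 0.0250 min⁻¹, a gap read through a scatter of 0.3 percentage points. Elm carries the same 0.30 mM of free catalyst but less substrate, 0.075 M against 0.11 M, and at −25 °C reads 0.00399 min⁻¹, lower than larch, so temperature and charge differ together between those two runs.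

The reckoning here doubles the larch constant in each of two equal steps of temperature on the way to 20 °C, giving a mean constant of 0.103 min⁻¹, and halves it in each of two such steps for −20 °C, giving 0.00644 min⁻¹. In this reckoning the exponent of a stretch is its mean constant times its length; exponents add, and substrate left is e to minus their sum. Zeta gets 2.06, or 87.3% target. Beta gets 1.48, or 77.2%, less than zeta.

The forecast names zeta and gives alpha 10.9%, zeta 85%, beta 74% and gamma 40.5%. Its zeta stands a little lower than the reckoning here, and it warns that “catalyst death or a changed order there is untested”.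

The flasks give alpha 8.58%, zeta 57.3%, beta 51.0% and gamma 37.9%, so zeta leads.

    substrate + free catalyst → catalyst intermediate (k = 320 M⁻¹ min⁻¹, Ea = 36.0 kJ mol⁻¹)
    catalyst intermediate → free catalyst + target (k = 480 min⁻¹, Ea = 73.0 kJ mol⁻¹)
    free catalyst ⇌ dormant form (K = 3.20, k = 0.130 min⁻¹, Ea = 78.0 kJ mol⁻¹, ΔH = −33.0 kJ mol⁻¹)
    (constants at 20 °C)

Zeta's exponent reads 0.851 where 0.103 min⁻¹ promised 2.06. Zeta's target stands at 57.3% in part because free catalyst passes into the dormant form, an off-cycle reservoir, and in part because of the hour of the reading: without that path zeta reaches 84.1%, and left to 200 min it holds 99.3%. In beta, 0.103 min⁻¹ promised 1.44 for the hot stretch. Zeta's own mean up to half conversion, ln(2) over 14.2 min, put in its place beside 0.00644 min⁻¹, gives 0.722, or 51.4% target, and beta holds 51.0%.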